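Time is the first thing you would turn on this flask, which repeats zeta but whose last asked time lies beyond zeta's last reading.

| flask | substrate | other conformer | solid reagent | remark | time |
|---|---|---|---|---|---|
| zeta | 0.050 M | 0.0125 M | 0.050 M | the very flask that is asked about, followed so far |  |
| epsilon | 0.10 M | 0.0125 M | 0.050 M | run made earlier |  |
| flask | 0.050 M | 0.0125 M | 0.0500 M |  | 5.0 d |

zeta run (percent of the substrate and other conformer together charged)

| time / h | isomer of the product / % | target / % |
|---|---|---|
| 2.00 | 2.9 | 6.1 |
| 5.00 | 6.6 | 15.1 |
| 10.0 | 14.7 | 25.8 |
| 15.0 | 20.5 | 33.9 |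
| 20.0 | 25.1 | 38.4 |

epsilon run (percent of the substrate and other conformer together charged)

| time / d | isomer of the product / % | target / % |
|---|---|---|
| 0.417 | 9.7 | 27.5 |
| 0.833 | 11.9 | 31.3 |
| 1.25 | 12.6 | 31.5 |
| 2.50 | 13.7 | 32.6 |
| 5.00 | 13.2 | 32.2 |

(readings scatter by 0.5 percentage points)

- solid, in amounts per volume of the solution: solid reagent
- the earlier runs were read with a standard deviation of 0.5 percentage points
- at the start none of the solid reagent is in solution

- ratio of isomer of the product to target at 1.0 h
- ratio of isomer of the product to target at 12 h
- ratio of isomer of the product to target at 5.0 d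

By hand, a longer wait should add product. Yet in epsilon, target plus isomer of the product reads 46.3% at 2.50 d and 45.4% at 5.00 d: a plateau, within the scatter.

Substrate comes next. Charged at twice zeta's level, it should favour target, and it does: at 0.417 d epsilon's ratio of isomer to target reads 0.353, below zeta's 0.570 at 10.0 h, the same time.

Then the solid reagent. Take it as the limiting reagent, one of it to one of product. For your flask that gives 80.0% as the reagent ceiling, c(solid reagent) divided by c(substrate) + c(other conformer). The same rule gives 44.4% for epsilon, against that plateau.

Now solve both ends. Early, I read the answers from zeta: for 1.0 h near the 0.437 read at 5.00 h, and between 0.570 and 0.605 for 12 h. Late, zeta's last reading leaves 17 percentage points under the ceiling. In zeta, isomer's share of new product reads 0.304 up to 5.00 h and 0.505 between 15.0 h and 20.0 h. Held at that last share, the room gives me 0.718 at 5.0 d.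

The forecast says 0.41, 0.57 and 0.75, holding that “the products do not interconvert”. Its end value stands above mine.

The flask gives 0.424, 0.576 and 0.769.

    substrate ⇌ other conformer (K = 3.80, k = 0.0235 h⁻¹)
    substrate + coupling partner → target (k = 2.98 L mol⁻¹ h⁻¹)
    coupling partner + other conformer → isomer of the product (k = 4.79 L mol⁻¹ h⁻¹)
    substrate → decomposition product (k = 2.55 × 10⁻⁴ h⁻¹)
    solid reagent ⇌ coupling partner, rate k5*(cs5 - [coupling partner]) while solid is left; crystals form when [coupling partner] > cs5 (solubility = 16.0 mM, k = 3.08 h⁻¹)

At 5.00 d, with solid reagent at 0% of its charge and coupling partner at 3.47 × 10⁻⁵ M, target 45.2% and isomer 34.7% sum to 79.9%, against the ceiling of 80.0%. The neighbour charged with 0.031 M of other conformer has a ceiling of 61.7%. Its isomer at 5.00 d, 33.8%, leaves target the rest of that ceiling, a ratio of 1.21, and that flask gives 1.21.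

(Readings and results stem from a simulated flask from invented constants; scatter was added.)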